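## Structural features

The target is an isoflavone: a 4H-chromen-4-one (benzo ring A fused to pyranone ring C) carrying an aryl ring B at C3. Ring B is itself fused to a 2,2-dimethyl-3,4-dihydro-2H-pyran (ring D), so rings B and D form an 8-hydroxy-2,2-dimethylchroman attached through its C6. Ring A bears hydroxyls at C5 and C7, and the third hydroxyl sits on ring B next to the ring D oxygen. There is no stereocentre: the only quaternary sp3 carbon, C2 of ring D, carries two methyl groups, so no question of neighbouring stereocentres arises. Fragile sites are the electrophilic C2 of ring C (hydroxide or alkoxide adds there, opens ring C and can excise C2 as formate), the tertiary alkyl aryl ether of ring D (it can ionise under strong acid), and the electron-rich free phenols (air-sensitive under base, and competing nucleophiles). The real difficulty is regiochemistry and oxygen bookkeeping: ring C must be closed between a 1,3,5-trioxygenated ring A and an unsymmetrical ring B/D unit, ring D must be annulated on the correct side of ring B, and three phenols must be unmasked at the end without damage to rings C and D. The feature exploited is that the oxygen-bearing carbons C5, C7 and C8a stand ortho, para and ortho to the carbonyl-bearing C4a. A 2,4,6-trifluorobenzoyl group therefore supplies, in one symmetrical unit, the leaving group for closure of O1–C8a and two further activated fluorides that stand in for the C5 and C7 hydroxyls.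

## Logic of the disconnections

**15 to 14.** The three O–CH3 bonds on the C5, C7 and chroman C8 oxygens are cut. Free phenols would quench every base used earlier and would compete as nucleophiles, so they stay masked as the smallest possible ethers until the end. The gain is that one operation releases all three hydroxyls. The demand is a cleavage that attacks methyl carbons only and leaves the tertiary C2–O bond of ring D and the pyranone intact.

**14 to 12 (through 13).** The C5–O and C7–O bonds are cut and replaced by C–F bonds. Both carbons are ortho or para to the C4 carbonyl, so the fluorides are activated for addition–elimination. The gain is that ring A goes back to a symmetrical trihalogenated arene in which no regiochemical question exists. The demand is that the alkoxide substitutes on ring A and that its reversible addition to C2 of ring C does no lasting harm, which calls for anhydrous conditions.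

**12 to 11.** The O1–C8a bond is cut (key step). This opens ring C to an enol whose oxygen is already five atoms from an ortho fluoride. The gain is an acyclic precursor that contains every carbon of the target. The demand is that the enolate oxygen closes the six-membered ring faster than anything attacks the para fluoride or the 1,3-dicarbonyl unit.

**11 to 8 and 9 (through 10).** The C3–C4 bond is cut, together with the exchange of the enol oxygen for an amine nitrogen. This separates the ring A block 9 from the ring B/D block 8 at the only carbon–carbon bond that joins them, and makes the synthesis convergent. The demand is acylation at carbon and not at nitrogen, and a hydrolysis that frees the enol without loss of the formyl carbon.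

**8 to 6 and 7, and 6 to 5.** The enamine C–N bond is cut and the aldehyde oxidation level is traced back to the primary alcohol. An arylacetaldehyde is labile; its conjugated enamine is the storable nucleophilic form, and the alcohol is the robust form that can be carried through the building of ring D. The demand is an oxidation that stops at the aldehyde and a condensation that outruns aldol reaction.

**5 to 4 to 3.** The C3–C4 saturation is removed, then the C4a–C4 and O1–C2 bonds of ring D are cut. The aryl propargyl ether has only one free ortho position, so the pericyclic cascade can deliver only the required ring fusion. The gain is that ring D comes from a phenol and a five-carbon unit. The demand is a thermal step tolerated by the free primary alcohol and a hydrogenation that does not cleave the allylic C–O bond.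

**3 to 1 and 2.** The ether bond between the phenol oxygen and the tertiary propargylic carbon is cut, which leads to two purchasable compounds. The demand is substitution at a tertiary centre, which needs copper catalysis, and selectivity for the phenol oxygen over the aliphatic hydroxyl, which the difference in acidity secures.

## Other disconnections considered

**Alternative 1:** The cut is made in ring D of the finished isoflavone, at the bond from the ring B carbon ortho to the ether oxygen (C5') to the ring D CH, and at the O–CMe2 bond.
- Forward step: the aryl 1,1-dimethylpropargyl ether A1 (5,7-dimethoxy-3-[3-methoxy-4-(2-methylbut-3-yn-2-yloxy)phenyl]-4H-chromen-4-one) would be heated near 200 °C in a high-boiling amine solvent. A [3,3] shift to the one free ortho carbon, a hydrogen shift and oxa-6π closure should give the chromene A2 (5,7-dimethoxy-3-(8-methoxy-2,2-dimethyl-2H-chromen-6-yl)-4H-chromen-4-one), which hydrogenation would convert into 14.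
- In favour: it is the same pericyclic sequence that the chosen route uses in step 2, and the regiochemistry is equally unambiguous because the other ortho position carries the methoxy group. Placing ring D last would also let one phenolic isoflavone serve several ring D variants.
- Against: it leaves the harder problem, ring C between rings A and B, unsolved. The 4'-oxygen must be kept distinct from three methoxy groups throughout the isoflavone synthesis, which costs a protection and a deprotection. The thermal step and the hydrogenation must then be run on the complete isoflavone, where the C2=C3 bond of ring C competes for hydrogen with the chromene double bond.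
- Comparison: on structure, both plans make ring D through the same two bonds and are equal in regiocontrol. On mechanism, the alternative is the equal of step 2 and differs only in timing; the chosen plan runs the cascade and the hydrogenation on a small phenethyl alcohol with no other reducible group. On step economy, the alternative is expected to be longer by about two protecting-group steps, though it has the better claim if analogues with other ring D units were wanted.

**Alternative 2:** Three bonds of ring C are cut at once, O1–C8a, C4–C4a and O1–C2. This leaves the acrylic acid A3 ((E)-3-methoxy-2-(8-methoxy-2,2-dimethylchroman-6-yl)acrylic acid) and the aryne precursor A4 (3,5-dimethoxy-2-(trimethylsilyl)phenyl trifluoromethanesulfonate).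
- Forward step: fluoride would release the aryne from A4 in the presence of the carboxylate of A3. The carboxylate oxygen should add to the aryne carbon remote from the neighbouring methoxy group, the aryl anion should take the acyl group intramolecularly (net insertion into the C–O bond), and the resulting phenoxide should close ring C by conjugate addition and expulsion of the methoxy group. The product would be A5 (5,7-dimethoxy-3-(8-methoxy-2,2-dimethylchroman-6-yl)-4H-chromen-4-one, the same compound as 14).
- In favour: three bonds in one operation and high convergence. It arrives at the trimethyl ether without fluoride–alkoxide exchange, so it is better than the chosen plan by one step after ring closure and spares ring C the alkoxide of step 8.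
- Against: A4 is not a catalogue compound and needs about three steps, and A3 needs formylation, O-methylation and saponification of a ring D arylacetic ester. The acyl transfer must compete with simple protonation of the aryl anion, which would stop at the aryl ester, and the carbonyl concerned is a deactivated, vinylogous carbonate-like one flanked by an aryl group. The site selectivity of the unsymmetrical aryne rests on one methoxy group and need not be complete.
- Comparison: on structure, both plans form O1–C8a on ring A, but the chosen plan takes C4–C4a ready-made in 9 and uses a symmetrical ring, whereas the alternative must control aryne regiochemistry. On mechanism, the chosen closure is a tethered addition–elimination and the alternative is an intermolecular cascade of three events through a high-energy intermediate. On step count, the alternative is equal or shorter in its longest linear sequence but longer in total once A4 is made.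

**Alternative 3:** Ring A is cut at C4a–C5 and C8–C8a. This leaves the bromopyranone A6 (3-bromo-5-(8-methoxy-2,2-dimethylchroman-6-yl)-4H-pyran-4-one) and the dioxygenated silyl ketene acetal diene A7 ((E)-1,3-dimethoxy-1-(trimethylsilyloxy)buta-1,3-diene).
- Forward step: A7 would add across the brominated double bond of A6, its CH2 terminus to the oxygen-bearing β-carbon (future C8a) and its ketene acetal carbon to the brominated α-carbon (future C4a). Loss of the bromide with the adjacent hydrogen and of one methoxy group would aromatise the new ring to A8 (5-hydroxy-7-methoxy-3-(8-methoxy-2,2-dimethylchroman-6-yl)-4H-chromen-4-one).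
- In favour: the oxygen pattern of ring A comes with the diene and C5 arrives as the free, chelated hydroxyl. Only two methyl ethers remain to be cleaved, which is better than the chosen plan's three, and no fluoride exchange is needed.
- Against: this benzannulation is established for halogenated quinones, which are doubly activated dienophiles. A 4-pyranone is a cross-conjugated vinylogous ester with some aromatic stabilisation and should be far less reactive. The moisture-sensitive diene could instead add at the other β-carbon, next to the aryl group, or simply hydrolyse. A6 would require a selective mono-arylation of a symmetrical dihalopyranone.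
- Comparison: on structure, the alternative builds two C–C bonds of ring A where the chosen plan builds one C–O bond of ring C and takes ring A whole from 9. On mechanism, the orientation of the cycloaddition must be steered by the bromine and the carbonyl, while the chosen ring closure has no regiochemical choice. On step economy, the two are expected to be close once A6 is counted, and the alternative is the equal of the chosen plan in fixing the ring A oxygen pattern unambiguously.

Key step: step 7

Assumption on the chemistry: 1 (homovanillyl alcohol), 2, 7 and 9 are purchased. Entry at the alcohol oxidation level is preferred to an arylacetic ester because oxidation of a primary alcohol reaches the arylacetaldehyde more reliably than partial reduction of an ester, and no esterification step is needed. Compound 11 is drawn as the chelated Z enol (hydroxyl cis to the aroyl group), which is the geometry that can close.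

## Route

Step 1
Reactants: 1 4-(2-hydroxyethyl)-2-methoxyphenol (homovanillyl alcohol); 2 3-chloro-3-methylbut-1-yne
Product: 3 2-[3-methoxy-4-(2-methylbut-3-yn-2-yloxy)phenyl]ethan-1-ol
Conditions: 2 (1.5 equiv), DBU, CuCl2 (cat.), MeCN, 0 °C to rt
Reagents that add atoms: none
Why: Copper-catalysed propargylic substitution through a copper acetylide lets the phenoxide alkylate at the tertiary carbon; DBU deprotonates only the phenol, so the neutral aliphatic hydroxyl should not compete.

Step 2
Reactants: 3 2-[3-methoxy-4-(2-methylbut-3-yn-2-yloxy)phenyl]ethan-1-ol
Product: 4 2-(8-methoxy-2,2-dimethyl-2H-chromen-6-yl)ethan-1-ol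
Conditions: PhNEt2, 190 °C
Reagents that add atoms: none
Why: Aromatic propargyl Claisen rearrangement to the only free ortho position, followed by enolisation, 1,5-hydrogen shift and oxa-6π electrocyclisation, should give the 2H-chromene as a single regioisomer, since the other ortho carbon carries the methoxy group and cannot rearomatise.

Step 3
Reactants: 4 2-(8-methoxy-2,2-dimethyl-2H-chromen-6-yl)ethan-1-ol
Product: 5 2-(8-methoxy-2,2-dimethylchroman-6-yl)ethan-1-ol
Conditions: H2 (1 atm), 10% Pd/C, EtOAc, rt
Reagents that add atoms: none
Why: Catalytic hydrogenation of the styrene-type C3=C4 bond of ring D; the aryl ethers, the tertiary C–O bond and the primary alcohol are inert under these mild conditions.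

Step 4
Reactants: 5 2-(8-methoxy-2,2-dimethylchroman-6-yl)ethan-1-ol
Product: 6 2-(8-methoxy-2,2-dimethylchroman-6-yl)acetaldehyde
Conditions: DMP, CH2Cl2, 0 °C to rt
Reagents that add atoms: none
Why: Dess–Martin oxidation stops at the aldehyde under non-aqueous, near-neutral conditions, which limits enolisation and aldol reaction of the arylacetaldehyde; the crude aldehyde is taken on at once.

Step 5
Reactants: 6 2-(8-methoxy-2,2-dimethylchroman-6-yl)acetaldehyde; 7 morpholine
Product: 8 (E)-4-[2-(8-methoxy-2,2-dimethylchroman-6-yl)vinyl]morpholine
Conditions: 7 (1.5 equiv), 4 Å MS, toluene, rt
Reagents that add atoms: none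
Why: Condensation of the aldehyde with the secondary amine and removal of water should give the enamine conjugated with the aryl ring, as the E isomer for steric reasons; this turns the labile aldehyde into the carbon nucleophile needed next.

Step 6
Reactants: 8 (E)-4-[2-(8-methoxy-2,2-dimethylchroman-6-yl)vinyl]morpholine; 9 2,4,6-trifluorobenzoyl chloride
Product: 11 (Z)-3-hydroxy-2-(8-methoxy-2,2-dimethylchroman-6-yl)-1-(2,4,6-trifluorophenyl)prop-2-en-1-one, via morpholino enaminone 10 (not isolated)
Conditions: 9 (1.05 equiv), Et3N, CH2Cl2, 0 °C to rt; then 2 M aq. HCl, THF, rt
Reagents that add atoms: water, O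
Why: Enamine C-acylation of the Stork type at the aryl-bearing β-carbon, with Et3N taking the proton, should give the vinylogous amide 10; aqueous acid then hydrolyses it to the 1,3-dicarbonyl compound, which rests as the internally hydrogen-bonded Z enol 11. The acid chloride has no α-hydrogen and any N-acylation is reversible, so carbon acylation should prevail.

Step 7
Reactants: 11 (Z)-3-hydroxy-2-(8-methoxy-2,2-dimethylchroman-6-yl)-1-(2,4,6-trifluorophenyl)prop-2-en-1-one
Product: 12 5,7-difluoro-3-(8-methoxy-2,2-dimethylchroman-6-yl)-4H-chromen-4-one
Conditions: K2CO3 (2 equiv), DMF (0.05 M), rt to 40 °C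
Reagents that add atoms: none
Why: K2CO3 deprotonates the acidic enol of 11 and the enolate oxygen adds to one fluorine-bearing ortho carbon (the future C8a), giving an anionic sigma complex whose charge is delocalised onto the ketone oxygen and onto the ring carbons that carry the two remaining fluorines, where their inductive pull stabilises it; loss of fluoride then restores aromaticity (addition–elimination SNAr) and forms O1–C8a. The closest known reaction type is the closure of 2-fluoroaryl 1,3-dicarbonyl enolates to chromones, the oxygen counterpart of the cycloaracylation used for 4-quinolones. Ring C closes as a six-membered ring by attack of oxygen on an sp2 carbon, with the breaking C–F bond lying outside the new ring (6-exo-trig in the addition step). No stereocentre is created. The selectivities needed are oxygen versus carbon attack, ortho versus para fluoride, and ring closure versus intermolecular substitution: carbon attack would require a four-membered ring, the para fluoride cannot be reached by the tethered oxygen, the two ortho fluorides are interchanged by rotation about the aryl–carbonyl bond so that either gives 12, and moderate dilution keeps the six-membered closure ahead of bimolecular attack at the para position. Only the Z enolate can close, but the delocalised enolate interconverts its geometries freely, so the geometry of 11 is not critical. Dry carbonate near room temperature should avoid deformylation of the 1,3-dicarbonyl unit and premature exchange of the C5 and C7 fluorides, which remain ortho and para to the carbonyl and are kept for step 8.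

Step 8
Reactants: 12 5,7-difluoro-3-(8-methoxy-2,2-dimethylchroman-6-yl)-4H-chromen-4-one
Product: 14 5,7-dimethoxy-3-(8-methoxy-2,2-dimethylchroman-6-yl)-4H-chromen-4-one, via 5-fluoro-7-methoxy isoflavone 13 (not isolated)
Conditions: NaOMe (5 equiv), anhydrous MeOH–THF, 60 °C; then AcOH
Reagents that add atoms: sodium methoxide, [Na+].[O-]C
Why: Twofold SNAr of fluorides ortho and para to the C4 carbonyl, the unhindered C7 fluoride expected to go first. Addition of methoxide to C2 of ring C is reversible in the absence of water, and the acidic quench re-closes any opened material, so the chromone should be recovered intact.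

Step 9
Reactants: 14 5,7-dimethoxy-3-(8-methoxy-2,2-dimethylchroman-6-yl)-4H-chromen-4-one
Product: 15 5,7-dihydroxy-3-(8-hydroxy-2,2-dimethylchroman-6-yl)-4H-chromen-4-one (target)
Conditions: BBr3 (8 equiv), CH2Cl2, −78 °C to rt; then MeOH, H2O
Reagents that add atoms: none
Why: Lewis acid ether cleavage: boron coordinates each methoxy oxygen and bromide attacks the methyl carbon, the chelated C5 ether going first and the C7 and chroman C8 ethers on warming. The 2,2-dimethylchroman is the ring that acid-mediated cyclisation of a prenylphenol produces, so a ring D that ionises at its tertiary C–O bond is expected to close again rather than be lost.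

## Compound list

1 | 4-(2-hydroxyethyl)-2-methoxyphenol (homovanillyl alcohol) | COc1cc(CCO)ccc1O | starting material
2 | 3-chloro-3-methylbut-1-yne | CC(C)(Cl)C#C | starting material
3 | 2-[3-methoxy-4-(2-methylbut-3-yn-2-yloxy)phenyl]ethan-1-ol | COc1cc(CCO)ccc1OC(C)(C)C#C | intermediate
4 | 2-(8-methoxy-2,2-dimethyl-2H-chromen-6-yl)ethan-1-ol | COc1cc(CCO)cc2C=CC(C)(C)Oc12 | intermediate
5 | 2-(8-methoxy-2,2-dimethylchroman-6-yl)ethan-1-ol | COc1cc(CCO)cc2CCC(C)(C)Oc12 | intermediate
6 | 2-(8-methoxy-2,2-dimethylchroman-6-yl)acetaldehyde | COc1cc(CC=O)cc2CCC(C)(C)Oc12 | intermediate
7 | morpholine | C1COCCN1 | starting material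
8 | (E)-4-[2-(8-methoxy-2,2-dimethylchroman-6-yl)vinyl]morpholine | COc1cc(/C=C/N2CCOCC2)cc2CCC(C)(C)Oc12 | intermediate
9 | 2,4,6-trifluorobenzoyl chloride | O=C(Cl)c1c(F)cc(F)cc1F | starting material
10 | (E)-2-(8-methoxy-2,2-dimethylchroman-6-yl)-3-(morpholin-4-yl)-1-(2,4,6-trifluorophenyl)prop-2-en-1-one (E expected; geometry without consequence) | O=C(c1c(F)cc(F)cc1F)/C(=C/N1CCOCC1)c1cc(OC)c2OC(C)(C)CCc2c1 | intermediate (not isolated)
11 | (Z)-3-hydroxy-2-(8-methoxy-2,2-dimethylchroman-6-yl)-1-(2,4,6-trifluorophenyl)prop-2-en-1-one | O/C=C(/c1cc(OC)c2OC(C)(C)CCc2c1)C(=O)c1c(F)cc(F)cc1F | intermediate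
12 | 5,7-difluoro-3-(8-methoxy-2,2-dimethylchroman-6-yl)-4H-chromen-4-one | COc1cc(-c2coc3cc(F)cc(F)c3c2=O)cc2CCC(C)(C)Oc12 | intermediate
13 | 5-fluoro-7-methoxy-3-(8-methoxy-2,2-dimethylchroman-6-yl)-4H-chromen-4-one | COc1cc(F)c2c(c1)occ(-c1cc(OC)c3OC(C)(C)CCc3c1)c2=O | intermediate (not isolated)
14 | 5,7-dimethoxy-3-(8-methoxy-2,2-dimethylchroman-6-yl)-4H-chromen-4-one | COc1cc(OC)c2c(c1)occ(-c1cc(OC)c3OC(C)(C)CCc3c1)c2=O | intermediate
15 | 5,7-dihydroxy-3-(8-hydroxy-2,2-dimethylchroman-6-yl)-4H-chromen-4-one | CC1(C)CCc2cc(-c3coc4cc(O)cc(O)c4c3=O)cc(O)c2O1 | target

## Step count and least certain steps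

Total number of steps: 9. Longest linear sequence: 9 steps (1 to 15); 2, 7 and 9 enter as purchased reagents.

**Step 7 (key step).** The most likely failure is intermolecular attack of the enolate oxygen, or of adventitious hydroxide or dimethylamine from the solvent, on the unhindered para fluoride in competition with ring closure. The second risk is base-induced loss of the formyl carbon from the 1,3-dicarbonyl unit before closure. The fallback is the deoxybenzoin route, which closes ring C through O1–C2 instead. It sets out from 6 and comes back to the route at 14, bypassing 12 and step 8. Oxidation of 6 with NaClO2, NaH2PO4 and 2-methylbut-2-ene in aqueous t-BuOH would give 2-(8-methoxy-2,2-dimethylchroman-6-yl)acetic acid F1. Acylation of 3,5-dimethoxyphenol with F1 in BF3·OEt2 at about 80 °C, ortho to the hydroxyl, would give 1-(2-hydroxy-4,6-dimethoxyphenyl)-2-(8-methoxy-2,2-dimethylchroman-6-yl)ethan-1-one F2. Heating F2 with N,N-dimethylformamide dimethyl acetal would supply C2 and close ring C by attack of the phenol oxygen with loss of dimethylamine, giving 14.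

**Step 6.** Acylation may stall at nitrogen, which returns the aldehyde and an amide on work-up, or occur twice. The acid hydrolysis of the vinylogous amide may be incomplete or may be accompanied by loss of the formyl carbon. The fallback builds the ketone first and adds the one-carbon unit afterwards. It sets out from 6 and comes back at 11. Addition of the Grignard reagent prepared from 1-bromo-2,4,6-trifluorobenzene and iPrMgCl (THF, −20 °C) to 6 would give racemic 2-(8-methoxy-2,2-dimethylchroman-6-yl)-1-(2,4,6-trifluorophenyl)ethan-1-ol F3. Dess–Martin oxidation would give 2-(8-methoxy-2,2-dimethylchroman-6-yl)-1-(2,4,6-trifluorophenyl)ethan-1-one F4. Claisen formylation of F4 with ethyl formate and NaH (THF, 0 °C), followed by an acidic quench, would give 11. If the sodium enolate closes in the flask, the product is 12 and step 7 is absorbed.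

**Step 8.** Methoxide may add to C2 and hold ring C open as the phenoxide, on which fluoride exchange is slow; traces of water would then cut out C2 as formate. The second substitution may also stall after the first methoxy group is in place. The fallback installs the ring A oxygens before ring closure, so that no alkoxide meets the chromone. It sets out from 8 and comes back at 14.
- Lithiation of 1-fluoro-3,5-dimethoxybenzene between fluorine and methoxy (n-BuLi, THF, −78 °C) and quenching with CO2 would give 2-fluoro-4,6-dimethoxybenzoic acid F5.
- Oxalyl chloride with catalytic DMF would give 2-fluoro-4,6-dimethoxybenzoyl chloride F6.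
- Acylation of 8 with F6 as in step 6 would give (E)-1-(2-fluoro-4,6-dimethoxyphenyl)-2-(8-methoxy-2,2-dimethylchroman-6-yl)-3-(morpholin-4-yl)prop-2-en-1-one F7, which is not isolated.
- Hydrolysis in the same flask would give (Z)-1-(2-fluoro-4,6-dimethoxyphenyl)-3-hydroxy-2-(8-methoxy-2,2-dimethylchroman-6-yl)prop-2-en-1-one F8.
- K2CO3 in DMF at 80–100 °C would close ring C by displacement of the single ortho fluoride, the same reaction type as step 7 on a less activated ring, to give 14.

**Step 9.** The tertiary C2–O bond of ring D may ionise under the excess of BBr3, with ring opening or elimination. The least activated methyl ether, at C7, may be cleaved incompletely in the time the rest of the molecule tolerates. The fallback removes the ring A groups by hydrogenolysis and the last methyl group by a nucleophile, so no Lewis acid is used. It sets out from 12 and comes back at 15.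
- Exchange of both fluorides with sodium benzyloxide (BnOH, NaH, THF–DMF) would give 5,7-bis(benzyloxy)-3-(8-methoxy-2,2-dimethylchroman-6-yl)-4H-chromen-4-one F9.
- Hydrogenolysis (H2, 10% Pd/C, EtOAc–MeOH) would give 5,7-dihydroxy-3-(8-methoxy-2,2-dimethylchroman-6-yl)-4H-chromen-4-one F10.
- NaSEt in DMF at about 130 °C would remove the one remaining methyl group by SN2 attack at the methyl carbon, giving 15. This mechanism cannot touch the tertiary carbon of ring D, and the ring A phenoxides formed under these conditions protect ring C against addition of the thiolate.

## Further compounds

F1 | step 7 | 2-(8-methoxy-2,2-dimethylchroman-6-yl)acetic acid | COc1cc(CC(=O)O)cc2CCC(C)(C)Oc12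
F2 | step 7 | 1-(2-hydroxy-4,6-dimethoxyphenyl)-2-(8-methoxy-2,2-dimethylchroman-6-yl)ethan-1-one | COc1cc(O)c(C(=O)Cc2cc(OC)c3OC(C)(C)CCc3c2)c(OC)c1
F3 | step 6 | 2-(8-methoxy-2,2-dimethylchroman-6-yl)-1-(2,4,6-trifluorophenyl)ethan-1-ol (racemic) | COc1cc(CC(O)c2c(F)cc(F)cc2F)cc2CCC(C)(C)Oc12
F4 | step 6 | 2-(8-methoxy-2,2-dimethylchroman-6-yl)-1-(2,4,6-trifluorophenyl)ethan-1-one | COc1cc(CC(=O)c2c(F)cc(F)cc2F)cc2CCC(C)(C)Oc12
F5 | step 8 | 2-fluoro-4,6-dimethoxybenzoic acid | COc1cc(F)c(C(=O)O)c(OC)c1
F6 | step 8 | 2-fluoro-4,6-dimethoxybenzoyl chloride | COc1cc(F)c(C(=O)Cl)c(OC)c1
F7 | step 8 | (E)-1-(2-fluoro-4,6-dimethoxyphenyl)-2-(8-methoxy-2,2-dimethylchroman-6-yl)-3-(morpholin-4-yl)prop-2-en-1-one | O=C(c1c(F)cc(OC)cc1OC)/C(=C/N1CCOCC1)c1cc(OC)c2OC(C)(C)CCc2c1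
F8 | step 8 | (Z)-1-(2-fluoro-4,6-dimethoxyphenyl)-3-hydroxy-2-(8-methoxy-2,2-dimethylchroman-6-yl)prop-2-en-1-one | O/C=C(/c1cc(OC)c2OC(C)(C)CCc2c1)C(=O)c1c(F)cc(OC)cc1OC
F9 | step 9 | 5,7-bis(benzyloxy)-3-(8-methoxy-2,2-dimethylchroman-6-yl)-4H-chromen-4-one | COc1cc(-c2coc3cc(OCc4ccccc4)cc(OCc4ccccc4)c3c2=O)cc2CCC(C)(C)Oc12
F10 | step 9 | 5,7-dihydroxy-3-(8-methoxy-2,2-dimethylchroman-6-yl)-4H-chromen-4-one | COc1cc(-c2coc3cc(O)cc(O)c3c2=O)cc2CCC(C)(C)Oc12
A1 | alternative 1 | 5,7-dimethoxy-3-[3-methoxy-4-(2-methylbut-3-yn-2-yloxy)phenyl]-4H-chromen-4-one | COc1cc(OC)c2c(c1)occ(-c1ccc(OC(C)(C)C#C)c(OC)c1)c2=O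
A2 | alternative 1 | 5,7-dimethoxy-3-(8-methoxy-2,2-dimethyl-2H-chromen-6-yl)-4H-chromen-4-one | COc1cc(OC)c2c(c1)occ(-c1cc(OC)c3OC(C)(C)C=Cc3c1)c2=O
A3 | alternative 2 | (E)-3-methoxy-2-(8-methoxy-2,2-dimethylchroman-6-yl)acrylic acid | CO/C=C(/C(=O)O)c1cc(OC)c2OC(C)(C)CCc2c1
A4 | alternative 2 | 3,5-dimethoxy-2-(trimethylsilyl)phenyl trifluoromethanesulfonate | COc1cc(OC)c([Si](C)(C)C)c(OS(=O)(=O)C(F)(F)F)c1
A5 | alternative 2 | 5,7-dimethoxy-3-(8-methoxy-2,2-dimethylchroman-6-yl)-4H-chromen-4-one (identical with 14) | COc1cc(OC)c2c(c1)occ(-c1cc(OC)c3OC(C)(C)CCc3c1)c2=O
A6 | alternative 3 | 3-bromo-5-(8-methoxy-2,2-dimethylchroman-6-yl)-4H-pyran-4-one | COc1cc(-c2cocc(Br)c2=O)cc2CCC(C)(C)Oc12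
A7 | alternative 3 | (E)-1,3-dimethoxy-1-(trimethylsilyloxy)buta-1,3-diene | C=C(OC)/C=C(\OC)O[Si](C)(C)C
A8 | alternative 3 | 5-hydroxy-7-methoxy-3-(8-methoxy-2,2-dimethylchroman-6-yl)-4H-chromen-4-one | COc1cc(O)c2c(c1)occ(-c1cc(OC)c3OC(C)(C)CCc3c1)c2=O
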